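(The runs are calculated on assumed constants; the scatter is artificial.)

The constants I had were the charges and two runs, all at one catalyst charge.

in all of them: free catalyst 0.11 mM
- spring: substrate 0.0067 M; run made earlier
- dusk: substrate 0.015 M; run made earlier
- flask: substrate 0.010 M

| run | time / min | product / % | substrate / % |
|---|---|---|---|
| spring | 1.50 | 13 | 85 |
| spring | 3.00 | 25 | 72 |
| spring | 5.00 | 40 | 60 |
| spring | 6.00 | 46 | 53 |
| spring | 8.00 | 60 | 39 |
| spring | 10.0 | 71 | 31 |
| dusk | 0.833 | 5 | 95 |
| dusk | 1.33 | 8 | 90 |
| dusk | 2.00 | 10 | 89 |
| dusk | 4.00 | 21 | 80 |
| dusk | 6.00 | 26 | 75 |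
| dusk | 10.0 | 44 | 54 |

(scatter of a reading: 1.5 percentage points)

1. factor on the rate of making product when 10% of the substrate are converted if free catalyst is charged twice over
2. factor on the rate when 10% of the substrate are converted if free catalyst is charged at 1.2 mM instead

- no earlier run changes the charge of free catalyst; that part of a forecast is a guess

At 6.00 min the spring run had made 46% of its charge, and the dusk run 26% of its larger one. So the rate rose less than the substrate charge.

I turned the question round. For the rate to follow the charge, by 10.9 at 1.2 mM, the catalyst must stand alike at 10% conversion at both charges. So I counted the rounds to that conversion (turnovers): substrate used up by then per catalyst charged, 9.09 in the flask.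

Doubling gave 4.55 rounds, still several, so I took a factor a little under 2. At 1.2 mM it gave 0.833, fewer than one. I guessed that factor near 10.9, though the count did not show that the catalyst stood alike.

The forecast gave 1.7 (1.3 to 2.1) and 7 (3 to 11.5), saying “I lean towards near first order”. Its second figure stood below mine.

The simulation gave 1.84 and 12.8.

    substrate + free catalyst ⇌ catalyst intermediate A (K = 160 L mol⁻¹, k = 470 L mol⁻¹ s⁻¹)
    catalyst intermediate A → catalyst intermediate B (k = 0.237 s⁻¹)
    catalyst intermediate B → free catalyst + product (k = 13.3 s⁻¹)
    2 catalyst intermediate A ⇌ resting dimer (K = 8400 L mol⁻¹, k = 139 L mol⁻¹ s⁻¹)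

With 4.55 rounds, the factor was 0.920 of the charge multiple. With 0.833 rounds, it was 1.17 of it. In the flask at 1.20 min, before the 9.09 rounds were done at 1.27 min, the resting dimer held 26.9% of the catalyst charged, counted twice per dimer, beside catalyst intermediate A at 41.4% and free catalyst at 30.9%. The step from catalyst intermediate A to catalyst intermediate B then ran on, half its turnover up to 12.0 min done by 5.34 min, and at 12.0 min the flask's resting dimer stood at 15.5%.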